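Abbreviations: TBS = tert-butyldimethylsilyl, TBSO = tert-butyldimethylsilyloxy. Carbon numbers C1–C17 are the cembrane numbers of the target: C1 is the ring CH that carries C15, C16 is the lactone carbonyl and C17 the exocyclic methylene.

## Analysis of the target

- The target 37 is a cembranolide, (1S,3S,4E,7Z,11R,12S)-11-acetoxy-3-hydroxycembra-4,7,15(17)-trien-16,12-olide. A 14-membered carbocycle C1–C14 is bridged between C1 and C12 by a seven-membered α-methylene lactone (C1, C15, C16, ring oxygen, C12, C13, C14), with methyl groups on C4, C8 and C12.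
- There are four stereocentres. C11 (secondary acetate) and C12 (fully substituted, bearing the lactone oxygen) are vicinal. C1 and C12 are 1,4-related across C13–C14, and the two arms of the macrocycle (C2 and C11) are trans on the lactone ring. C3 is an allylic carbinol 1,3 to C1.
- The unsaturation is a skipped diene, 4E and 7Z, both alkenes trisubstituted, with a doubly allylic C6.
- Sensitive groups are the α-methylene lactone (Michael acceptor, attacked by hydride donors and strong nucleophiles), the C11 acetate (bases), and the skipped diene (peracids, isomerisation). A C3 hydroxyl lies five atoms from C16, so in open-chain intermediates it can translactonise to a δ-lactone.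
- The hard points are a seven-membered lactone closed onto a tertiary oxygen that is itself a stereocentre, a Z trisubstituted alkene, a C3 centre with no rigid frame linking it to the others, and the macrocyclisation.
- The strategy rests on one feature. Without the ring oxygen, C16–C15–C1–C14–C13–C12 is a cyclohexane whose C12 is an all-carbon quaternary centre carrying a methyl and C11. That is the α-carbon of methacrolein with its formyl carbon as C11, so the tertiary C–O bond can be made by oxygen insertion with retention instead of by esterification.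

## Retrosynthetic reasoning

**C3–O.** The carbinol of 37 is taken back to the macrocyclic enone 36. A ring closure cannot be trusted to set an isolated stereocentre, whereas reagent-controlled reduction of an α-methyl enone can.

**C3–C4 (ring closure).** Enone 36 comes from the epimeric alcohols 35, and these from the acetoxy iodo aldehyde 34 by a Nozaki–Hiyama–Kishi closure. This bond joins an sp2 carbon to a carbonyl, tolerates acetate, lactone and enoate, and keeps the 4E geometry that is fixed beforehand in the alkenyl iodide.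

**C15=C17 and the oxygen functions.** Aldehyde 34 is taken back through 33, 32 and 31 to the bis-silyl ether 30, and 30 to lactone 27 by α-methylenation. The order is dictated by reactivity: methylenation needs a strong base, so it comes before the acetate and the aldehyde; it comes after the hydrometallation, which would reduce an enoate.

**C4–I and C8–C9.** The (E)-alkenyl iodide of 27 comes from the methyl alkyne of 25 by syn hydrozirconation–iodination. Compound 25 is cut at C8–C9 into the bromo lactone 17 and the enyne 23 (Negishi coupling). Fragment 23 carries the Z alkene ready-made; it is assembled from allylic bromide 21 and prop-1-ynylmagnesium bromide (22), with 21 coming from but-2-yn-1-ol (18) through iodide 20.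

**Lactone oxygen.** Lactone 17 is taken back to cyclohexanone 16 by Baeyer–Villiger oxidation, which replaces the C12–C16 bond by C12–O–C16. The more substituted carbon migrates with retention, so the quaternary centre becomes the tertiary C–O centre. This has to precede any trisubstituted alkene, which is why the diene is attached afterwards.

**C9.** Bromide 16 comes from the allyl ketone 13 through 14 and 15 by excision of the terminal alkene carbon. An allyl group is one carbon too long for C10–C9, but allylboration is the most reliable reagent-controlled way to set C11, and ozonolysis removes the extra carbon.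

**C1.** Ketone 13 comes from enone 12 by conjugate reduction, which creates C1 under ligand control.

**C1–C2 and carbonyl transposition.** Enone 12 comes from the tertiary allylic alcohol 11 by oxidative 1,3-transposition. Alcohol 11 comes from 10 and 9, and 9 from enone 7 and tert-butyl acetate (8) by 1,2-addition. This moves the carbonyl from C1 to C16, next to the quaternary carbon, where the Baeyer–Villiger step needs it. The ester is reduced at once so that the lactone is later the only enolisable ester.

**C10–C11.** Silyl ether 7 comes from alcohol 6, and 6 from aldehyde 4 by asymmetric allylboration of the formyl group.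

**C12–C16 and C13–C14.** Aldehyde 4 is the Diels–Alder adduct (after hydrolysis of 3) of the aminosiloxydiene 1 and methacrolein (2). Both partners are commercial, and the cycloaddition delivers the ring, the quaternary centre and both carbonyls in one step.

## Alternatives that were turned down

**Alternative 1: sulfone alkylation at C9–C10.**
- Disconnection and key step: the macrocycle is cut between C9 and C10. A C9 phenylsulfonyl carbanion of the linear bromo sulfone A2 displaces the C10 allylic bromide under high dilution and gives the 14-membered triene sulfone A1.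
- For: alkylation of a soft, stabilised carbanion by an allylic halide is among the most dependable cembrane ring closures. The fragments are open-chain terpenoid pieces and no sensitive group is present at ring closure.
- Against, for this target: in A1 the C11=C12 bond is still an alkene and the lactone carbons are a protected allylic alcohol. C11 and C12 must then be oxygenated on a triene, choosing one of three trisubstituted alkenes with no directing group near C11=C12, and with face control. The tertiary C12 oxygen must still close a seven-membered lactone. Reductive removal of an allylic sulfone next to the Z alkene can shift or isomerise that alkene.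
- Comparison: A1 is reached by a safer ring closure and probably in fewer steps than my macrocycle. The chosen route offers instead absolute control of C12 and a tertiary lactone C–O bond made without a selective oxidation of a polyene.

**Alternative 2: three-component carbocupration–allylation.**
- Disconnection and key step: C8–C9 and C6–C7 are cut. The alkylcopper species from Grignard reagent A4 adds syn across propyne A5, and the Z alkenylcopper is allylated in the same flask by the (E)-iodo allylic bromide A6, giving the iodo diene A3.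
- For: both alkene geometries follow from mechanism in one operation, and A3 already carries the C4 iodide. On the diene it is clearly stronger than my sequence, which needs a three-step fragment, a Negishi coupling and a late hydrozirconation.
- Against, for this target: it is a fragment synthesis. C11 arrives as a primary silyl ether, so C11–C12 must later be made with simultaneous control of a secondary and an oxygenated quaternary centre in an open chain. C1 and the tertiary seven-membered lactone stay unsolved. Grignard and copper reagents cannot be used once a lactone is present.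
- Comparison: the chosen strategy concedes the diene and gains the stereocentres and the lactone.

**Alternative 3: carbonylative lactonisation on the macrocycle.**
- Disconnection and key step: C15–C16 and C16–O are cut. A zerovalent palladium catalyst under CO converts the C15 enol triflate A8 into an acyl–palladium that the C12 tertiary hydroxyl captures, giving A7, the C3 silyl ether of the target.
- For: C16, the lactone and the exocyclic alkene appear in one late step, with no separate methylenation and with the Michael acceptor present only at the end. Its endgame is shorter than mine.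
- Against, for this target: trapping an acyl–palladium with a tertiary alcohol to form a seven-membered ring across a macrocycle is the slow combination of nucleophile and ring size. Reduction, intermolecular capture or acyl transfer from the C11 acetate can compete. The 14-membered ring with all four stereocentres and a C1 methyl ketone must be made first by other means, and the riskiest step then comes last.
- Comparison: the chosen route forms the tertiary C–O bond by a 1,2-shift with retention, not by attack of a tertiary alcohol, and puts its main risk in step 1.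

Key step: step 1

Assumption: the (R) bisphosphine of step 8 is written as the enantiomer that leads to (1S)-13 by analogy with simpler substrates; if a first run shows the opposite sense, the mirror-image catalyst is used and nothing else changes. In step 1 whichever enantiomer of the diol delivers (R)-4 is taken, as judged from a first run.

## Route

Step 1
Reactants: 1 (E)-1-(dimethylamino)-3-(tert-butyldimethylsilyloxy)buta-1,3-diene; 2 methacrolein
Product: 4 (R)-4-formyl-4-methylcyclohex-2-en-1-one, via amino silyl enol ether cycloadduct 3 (not isolated)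
Conditions: trans-2,2-dimethyl-α,α,α′,α′-tetra(1-naphthyl)-1,3-dioxolane-4,5-dimethanol (20 mol%, enantiomer giving (R)-4), toluene, −80 °C, 48 h; then HF (aq.), MeCN, −20 °C → rt
Reagents that add atoms: none
Why: The diol hydrogen-bonds to the aldehyde oxygen of 2 and lowers its LUMO, and the push–pull diene 1 adds in a concerted, strongly asynchronous [4+2] cycloaddition: the nucleophilic CH2 terminus bonds to the β-carbon (C13–C14) and the amino-bearing terminus to the α-carbon (C12–C16). The closest known reaction type is the hydrogen-bond-catalysed enantioselective Diels–Alder reaction of 1-amino-3-siloxydienes with α-substituted acroleins. The six-membered carbocycle C16–C15–C1–C14–C13–C12 is closed by the cycloaddition itself, both ring bonds forming in the same step. The one lasting stereocentre, quaternary C12, is set by the catalyst: one hydroxyl donates to the other, the free hydroxyl binds the carbonyl, and a naphthyl group shields one face of the enal so that the diene adds to the other with the formyl group endo. The regiochemistry needed (amino carbon next to the quaternary carbon) follows from the polarisation of the diene, whose largest HOMO coefficient lies on the unsubstituted terminus. The amino stereocentre of 3 does not matter, because the acid hydrolyses the silyl enol ether and eliminates dimethylamine to give enone 4. C12 carries no hydrogen, so neither this work-up nor later enolisations can erode it.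

Step 2
Reactants: 4 (R)-4-formyl-4-methylcyclohex-2-en-1-one
Product: 6 (4R)-4-[(1R)-1-hydroxybut-3-en-1-yl]-4-methylcyclohex-2-en-1-one, via diisopinocampheylborinate ester 5 (not isolated)
Conditions: lIpc2B(allyl) [from (−)-α-pinene], Et2O, −78 °C; then HOCH2CH2NH2, rt
Reagents that add atoms: B-allyldiisopinocampheylborane derived from (−)-α-pinene, C=CCB([C@H]1C[C@H]2C[C@@H]([C@@H]1C)C2(C)C)[C@H]1C[C@H]2C[C@@H]([C@@H]1C)C2(C)C
Why: Brown allylation through a closed chair transition state: the pinene ligands choose the Re face of the aldehyde (the sense that turns benzaldehyde into the R alcohol), which gives 11R whatever the weak bias of the quaternary centre. The aldehyde reacts far faster than the enone carbonyl at −78 °C, and the non-oxidative aminoethanol work-up spares the enone.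

Step 3
Reactants: 6 (4R)-4-[(1R)-1-hydroxybut-3-en-1-yl]-4-methylcyclohex-2-en-1-one
Product: 7 (4R)-4-[(1R)-1-(TBSO)but-3-en-1-yl]-4-methylcyclohex-2-en-1-one
Conditions: TBSOTf, 2,6-lutidine, CH2Cl2, −78 → 0 °C
Reagents that add atoms: tert-butyldimethylsilyl triflate, CC(C)(C)[Si](C)(C)OS(=O)(=O)C(F)(F)F
Why: Silylation with the triflate is needed for the neopentyl-type secondary alcohol; the hindered ether should survive the enolate, hydride, chromium, peracid and organometallic steps that follow.

Step 4
Reactants: 7 (4R)-4-[(1R)-1-(TBSO)but-3-en-1-yl]-4-methylcyclohex-2-en-1-one; 8 tert-butyl acetate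
Product: 9 tert-butyl 2-[(4R)-4-[(1R)-1-(TBSO)but-3-en-1-yl]-1-hydroxy-4-methylcyclohex-2-en-1-yl]acetate (both epimers at the carbinol carbon)
Conditions: LDA, 8, THF, −78 °C; then 7, −78 °C; AcOH
Reagents that add atoms: none
Why: Aldol-type 1,2-addition of a lithium ester enolate, which is the kinetic course with cyclohexenones at −78 °C; conjugate addition is further disfavoured because the β-carbon (C16) is neopentyl. The new carbinol centre is destroyed in step 7, so the epimers are carried on together.

Step 5
Reactants: 9 tert-butyl 2-[(4R)-4-[(1R)-1-(TBSO)but-3-en-1-yl]-1-hydroxy-4-methylcyclohex-2-en-1-yl]acetate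
Product: 10 (4R)-4-[(1R)-1-(TBSO)but-3-en-1-yl]-1-(2-hydroxyethyl)-4-methylcyclohex-2-en-1-ol (both C1 epimers)
Conditions: LiAlH4, Et2O, 0 °C
Reagents that add atoms: none
Why: Hydride reduction of the ester to the primary alcohol removes the second enolisable ester before a lactone exists (it would compete in step 17) and brings C3 to a level from which the aldehyde is one mild oxidation away. Silyl ether and alkenes are inert.

Step 6
Reactants: 10 (4R)-4-[(1R)-1-(TBSO)but-3-en-1-yl]-1-(2-hydroxyethyl)-4-methylcyclohex-2-en-1-ol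
Product: 11 (4R)-4-[(1R)-1-(TBSO)but-3-en-1-yl]-1-[2-(TBSO)ethyl]-4-methylcyclohex-2-en-1-ol (both C1 epimers)
Conditions: TBSCl, imidazole, CH2Cl2, 0 °C
Reagents that add atoms: tert-butyldimethylsilyl chloride, CC(C)(C)[Si](C)(C)Cl
Why: Selective silylation of the primary hydroxyl; the tertiary allylic alcohol does not react with the silyl chloride.

Step 7
Reactants: 11 (4R)-4-[(1R)-1-(TBSO)but-3-en-1-yl]-1-[2-(TBSO)ethyl]-4-methylcyclohex-2-en-1-ol
Product: 12 (6S)-6-[(1R)-1-(TBSO)but-3-en-1-yl]-3-[2-(TBSO)ethyl]-6-methylcyclohex-2-en-1-one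
Conditions: pyridinium chlorochromate, 4 Å molecular sieves, CH2Cl2, rt
Reagents that add atoms: pyridinium chlorochromate, [O-][Cr](=O)(=O)Cl.c1cc[nH+]cc1
Why: Babler–Dauben oxidative transposition: the tertiary allylic chromate ester undergoes a [3,3] shift that delivers oxygen to C16 and is oxidised there. This puts the carbonyl next to quaternary C12 and makes C1 the β-carbon that carries the C2–C3 chain.

Step 8
Reactants: 12 (6S)-6-[(1R)-1-(TBSO)but-3-en-1-yl]-3-[2-(TBSO)ethyl]-6-methylcyclohex-2-en-1-one
Product: 13 (2S,5S)-2-[(1R)-1-(TBSO)but-3-en-1-yl]-5-[2-(TBSO)ethyl]-2-methylcyclohexan-1-one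
Conditions: Cu(OAc)2·H2O (5 mol%), (R)-5,5′-bis[bis(3,5-di-tert-butyl-4-methoxyphenyl)phosphino]-4,4′-bi-1,3-benzodioxole (5 mol%), HSiMe(OEt)2, t-BuOH, toluene, 0 °C
Reagents that add atoms: none
Why: Ligand-controlled copper hydride conjugate reduction of a β,β-disubstituted cyclohexenone: the chiral bisphosphine–CuH delivers hydride to the C1 face anti to the C12 methyl, so the C2 chain ends up cis to that methyl and trans to the C11 chain (1S). t-BuOH protonates the copper enolate, and the unactivated terminal alkene should not react at 0 °C.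

Step 9
Reactants: 13 (2S,5S)-2-[(1R)-1-(TBSO)but-3-en-1-yl]-5-[2-(TBSO)ethyl]-2-methylcyclohexan-1-one
Product: 15 (2S,5S)-2-[(1R)-1-(TBSO)-3-hydroxypropyl]-5-[2-(TBSO)ethyl]-2-methylcyclohexan-1-one, via keto aldehyde 14 (not isolated)
Conditions: O3, CH2Cl2, −78 °C; Me2S, −78 °C → rt; then NaBH4, EtOH/CH2Cl2, −78 °C
Reagents that add atoms: ozone, [O-][O+]=O
Why: Ozonolysis removes the surplus terminal carbon of the allyl group. The β-silyloxy aldehyde is reduced at once at −78 °C, where an aldehyde reacts much faster than the hindered α-quaternary ketone.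

Step 10
Reactants: 15 (2S,5S)-2-[(1R)-1-(TBSO)-3-hydroxypropyl]-5-[2-(TBSO)ethyl]-2-methylcyclohexan-1-one
Product: 16 (2S,5S)-2-[(1R)-3-bromo-1-(TBSO)propyl]-5-[2-(TBSO)ethyl]-2-methylcyclohexan-1-one
Conditions: CBr4, PPh3, CH2Cl2, 0 °C
Reagents that add atoms: carbon tetrabromide, BrC(Br)(Br)Br
Why: Appel reaction. A primary bromide is chosen because, unlike an iodide, it is inert to the peracid of step 11 and still inserts zinc in step 15.

Step 11
Reactants: 16 (2S,5S)-2-[(1R)-3-bromo-1-(TBSO)propyl]-5-[2-(TBSO)ethyl]-2-methylcyclohexan-1-one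
Product: 17 (4S,7S)-7-[(1R)-3-bromo-1-(TBSO)propyl]-4-[2-(TBSO)ethyl]-7-methyloxepan-2-one
Conditions: mCPBA, NaHCO3, CH2Cl2, rt
Reagents that add atoms: meta-chloroperbenzoic acid, O=C(OO)c1cccc(Cl)c1
Why: Baeyer–Villiger oxidation: in the Criegee intermediate the tertiary C12 migrates in preference to the primary C15, and with retention. The all-carbon quaternary centre becomes the tertiary lactone C–O centre (12S) and the cyclohexanone becomes the seven-membered lactone; no alkene is present at this stage.

Step 12
Reactants: 18 but-2-yn-1-ol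
Product: 20 (Z)-3-iodobut-2-en-1-ol, via cyclic alkenylalanate 19 (not isolated)
Conditions: NaAlH2(OCH2CH2OMe)2, THF, 0 °C → rt; then I2, THF, −78 → 0 °C
Reagents that add atoms: iodine, II
Why: Alkoxide-directed trans-hydroalumination puts aluminium on C3 (the future C8) cis to the CH2O group; iodinolysis with retention gives the Z iodide.

Step 13
Reactants: 20 (Z)-3-iodobut-2-en-1-ol
Product: 21 (Z)-1-bromo-3-iodobut-2-ene
Conditions: CBr4, PPh3, CH2Cl2, 0 °C
Reagents that add atoms: carbon tetrabromide, BrC(Br)(Br)Br
Why: Appel bromination of a primary allylic alcohol under neutral conditions, which keeps the Z geometry.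

Step 14
Reactants: 21 (Z)-1-bromo-3-iodobut-2-ene; 22 prop-1-ynylmagnesium bromide
Product: 23 (Z)-2-iodohept-2-en-5-yne
Conditions: CuBr·SMe2 (10 mol%), THF, −20 °C → rt
Reagents that add atoms: none
Why: Copper-catalysed SN2 coupling of an alkynyl Grignard reagent with a primary allylic bromide gives the skipped enyne; the alkenyl iodide should not react with alkynyl magnesium or copper species at this temperature.

Step 15
Reactants: 17 (4S,7S)-7-[(1R)-3-bromo-1-(TBSO)propyl]-4-[2-(TBSO)ethyl]-7-methyloxepan-2-one; 23 (Z)-2-iodohept-2-en-5-yne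
Product: 25 (4S,7S)-7-[(1R,4Z)-1-(TBSO)-4-methylnon-4-en-7-yn-1-yl]-4-[2-(TBSO)ethyl]-7-methyloxepan-2-one, via alkylzinc bromide 24 (not isolated)
Conditions: Zn dust, I2 (5 mol%), DMA, 70 °C; then 23, Pd(PPh3)4 (5 mol%), THF/DMA, rt → 45 °C
Reagents that add atoms: none
Why: Negishi coupling: zinc inserts into the primary C–Br bond without attacking the lactone, and the alkylzinc couples with the alkenyl iodide under zerovalent palladium with retention of the Z geometry (C8–C9 bond). Alkyne and silyl ethers are inert.

Step 16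
Reactants: 25 (4S,7S)-7-[(1R,4Z)-1-(TBSO)-4-methylnon-4-en-7-yn-1-yl]-4-[2-(TBSO)ethyl]-7-methyloxepan-2-one
Product: 27 (4S,7S)-7-[(1R,4Z,7E)-1-(TBSO)-8-iodo-4-methylnona-4,7-dien-1-yl]-4-[2-(TBSO)ethyl]-7-methyloxepan-2-one, via alkenylzirconocene chloride 26 (not isolated)
Conditions: Cp2Zr(H)Cl (2.5 equiv), THF, rt → 50 °C; then I2, THF, 0 °C
Reagents that add atoms: iodine, II
Why: Syn hydrozirconation of the methyl alkyne; with excess Cp2Zr(H)Cl the adduct equilibrates to the regioisomer with zirconium on the methyl-bearing carbon C4, and iodinolysis with retention gives the (E)-alkenyl iodide. The alkyne should react faster than the lactone.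

Step 17
Reactants: 27 (4S,7S)-7-[(1R,4Z,7E)-1-(TBSO)-8-iodo-4-methylnona-4,7-dien-1-yl]-4-[2-(TBSO)ethyl]-7-methyloxepan-2-one
Product: 30 (4S,7S)-7-[(1R,4Z,7E)-1-(TBSO)-8-iodo-4-methylnona-4,7-dien-1-yl]-4-[2-(TBSO)ethyl]-7-methyl-3-methylideneoxepan-2-one, via Mannich base 28 (not isolated), via trimethylammonium iodide 29 (not isolated)
Conditions: LDA, THF, −78 °C; Me2N=CH2+ I−, −78 °C → rt; then MeI, MeOH, rt; then NaHCO3 (aq.), CH2Cl2, rt
Reagents that add atoms: dimethylmethyleneiminium iodide, C=[N+](C)C.[I-]
Why: Mannich methylenation: C15 is the only enolisable position, its lithium enolate adds to the iminium salt, and quaternisation followed by E1cB elimination gives the exocyclic alkene. At −78 °C the amide base should not attack the alkenyl iodide.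

Step 18
Reactants: 30 (4S,7S)-7-[(1R,4Z,7E)-1-(TBSO)-8-iodo-4-methylnona-4,7-dien-1-yl]-4-[2-(TBSO)ethyl]-7-methyl-3-methylideneoxepan-2-one
Product: 31 (4S,7S)-7-[(1R,4Z,7E)-1-(TBSO)-8-iodo-4-methylnona-4,7-dien-1-yl]-4-(2-hydroxyethyl)-7-methyl-3-methylideneoxepan-2-one
Conditions: HF·pyridine, pyridine, THF, 0 °C
Reagents that add atoms: none
Why: Buffered HF·pyridine cleaves the primary silyl ether and leaves the hindered C11 ether. The free C3 alcohol is oxidised in the next step without storage, because it could translactonise onto C16.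

Step 19
Reactants: 31 (4S,7S)-7-[(1R,4Z,7E)-1-(TBSO)-8-iodo-4-methylnona-4,7-dien-1-yl]-4-(2-hydroxyethyl)-7-methyl-3-methylideneoxepan-2-one
Product: 32 2-{(4S,7S)-7-[(1R,4Z,7E)-1-(TBSO)-8-iodo-4-methylnona-4,7-dien-1-yl]-7-methyl-3-methylidene-2-oxooxepan-4-yl}acetaldehyde
Conditions: Dess–Martin periodinane, NaHCO3, CH2Cl2, 0 °C → rt
Reagents that add atoms: none
Why: Dess–Martin oxidation of a primary alcohol under buffered, non-basic conditions that tolerate the alkenyl iodide, the skipped diene and the methylene lactone.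

Step 20
Reactants: 32 2-{(4S,7S)-7-[(1R,4Z,7E)-1-(TBSO)-8-iodo-4-methylnona-4,7-dien-1-yl]-7-methyl-3-methylidene-2-oxooxepan-4-yl}acetaldehyde
Product: 33 2-{(4S,7S)-7-[(1R,4Z,7E)-1-hydroxy-8-iodo-4-methylnona-4,7-dien-1-yl]-7-methyl-3-methylidene-2-oxooxepan-4-yl}acetaldehyde
Conditions: HF (48% aq.), MeCN, 0 °C → rt
Reagents that add atoms: none
Why: Aqueous HF removes the hindered secondary silyl ether. No primary alcohol is present any more, and lactone, aldehyde and alkenyl iodide are stable to the acid.

Step 21
Reactants: 33 2-{(4S,7S)-7-[(1R,4Z,7E)-1-hydroxy-8-iodo-4-methylnona-4,7-dien-1-yl]-7-methyl-3-methylidene-2-oxooxepan-4-yl}acetaldehyde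
Product: 34 (1R,4Z,7E)-8-iodo-4-methyl-1-[(2S,5S)-2-methyl-6-methylidene-7-oxo-5-(2-oxoethyl)oxepan-2-yl]nona-4,7-dien-1-yl acetate
Conditions: Ac2O, pyridine, 4-(dimethylamino)pyridine (cat.), CH2Cl2, 0 °C → rt
Reagents that add atoms: acetic anhydride, CC(=O)OC(C)=O
Why: Nucleophile-catalysed acetylation of the only hydroxyl; it is placed after the last strongly basic step (17), and the acetate then meets only neutral or mildly reducing conditions.

Step 22
Reactants: 34 (1R,4Z,7E)-8-iodo-4-methyl-1-[(2S,5S)-2-methyl-6-methylidene-7-oxo-5-(2-oxoethyl)oxepan-2-yl]nona-4,7-dien-1-yl acetate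
Product: 35 (1S,4E,7Z,11R,12S)-11-acetoxy-3-hydroxycembra-4,7,15(17)-trien-16,12-olide as a mixture of C3 epimers
Conditions: CrCl2 (10 equiv), NiCl2 (1 mol%), DMSO/THF, rt, 2 mM, slow addition
Reagents that add atoms: none
Why: Nozaki–Hiyama–Kishi reaction: nickel, reduced to the zerovalent state by divalent chromium, inserts into the C4–I bond, and transmetallation gives an alkenylchromium species that adds to the C3 aldehyde with retention of the 4E geometry, closing the 14-membered ring at C3–C4. Alkenylchromium reagents add to aldehydes and leave acetate, lactone and enoate alone; high dilution suppresses oligomers, and the C3 configuration is not relied on here.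

Step 23
Reactants: 35 (1S,4E,7Z,11R,12S)-11-acetoxy-3-hydroxycembra-4,7,15(17)-trien-16,12-olide (C3 epimers)
Product: 36 (1S,4E,7Z,11R,12S)-11-acetoxy-3-oxocembra-4,7,15(17)-trien-16,12-olide
Conditions: Dess–Martin periodinane, NaHCO3, CH2Cl2, 0 °C
Reagents that add atoms: none
Why: Dess–Martin oxidation of the allylic alcohols converges both epimers on one enone under conditions too mild to move the skipped diene into conjugation.

Step 24
Reactants: 36 (1S,4E,7Z,11R,12S)-11-acetoxy-3-oxocembra-4,7,15(17)-trien-16,12-olide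
Product: 37 CNP0130972.9, (1S,3S,4E,7Z,11R,12S)-11-acetoxy-3-hydroxycembra-4,7,15(17)-trien-16,12-olide
Conditions: (R)-1-methyl-3,3-diphenyltetrahydro-1H,3H-pyrrolo[1,2-c][1,3,2]oxazaborole (0.5 equiv), catecholborane, toluene/CH2Cl2, −78 °C
Reagents that add atoms: none
Why: Corey–Bakshi–Shibata reduction: the ketone binds the (R)-oxazaborolidine with the α-methylalkenyl group as the large and the C2 methylene as the small substituent, so hydride arrives on the face that gives the 3S carbinol. Catecholborane at −78 °C should not reduce the enoate, lactone or acetate, nor hydroborate the alkenes.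

## Compound list

1 | (E)-1-(dimethylamino)-3-(tert-butyldimethylsilyloxy)buta-1,3-diene | CN(C)/C=C/C(=C)O[Si](C)(C)C(C)(C)C | starting material
2 | methacrolein | C=C(C)C=O | starting material
3 | (1R,2S)-2-(dimethylamino)-1-methyl-4-(tert-butyldimethylsilyloxy)cyclohex-3-ene-1-carbaldehyde | O=C[C@]1(C)CCC(O[Si](C)(C)C(C)(C)C)=C[C@@H]1N(C)C | intermediate
4 | (R)-4-formyl-4-methylcyclohex-2-en-1-one | O=C[C@@]1(C)C=CC(=O)CC1 | intermediate
5 | diisopinocampheylborinate ester of 6 (boron on the C11 oxygen, isopinocampheyl groups from (−)-α-pinene) | C=CC[C@@H](OB([C@H]1C[C@H]2C[C@@H]([C@@H]1C)C2(C)C)[C@H]1C[C@H]2C[C@@H]([C@@H]1C)C2(C)C)[C@@]1(C)C=CC(=O)CC1 | intermediate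
6 | (4R)-4-[(1R)-1-hydroxybut-3-en-1-yl]-4-methylcyclohex-2-en-1-one | C=CC[C@@H](O)[C@@]1(C)C=CC(=O)CC1 | intermediate
7 | (4R)-4-[(1R)-1-(tert-butyldimethylsilyloxy)but-3-en-1-yl]-4-methylcyclohex-2-en-1-one | C=CC[C@@H](O[Si](C)(C)C(C)(C)C)[C@@]1(C)C=CC(=O)CC1 | intermediate
8 | tert-butyl acetate | CC(=O)OC(C)(C)C | starting material
9 | tert-butyl 2-[(4R)-4-[(1R)-1-(TBSO)but-3-en-1-yl]-1-hydroxy-4-methylcyclohex-2-en-1-yl]acetate (C1 epimers) | C=CC[C@@H](O[Si](C)(C)C(C)(C)C)[C@@]1(C)C=CC(O)(CC(=O)OC(C)(C)C)CC1 | intermediate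
10 | (4R)-4-[(1R)-1-(TBSO)but-3-en-1-yl]-1-(2-hydroxyethyl)-4-methylcyclohex-2-en-1-ol (C1 epimers) | C=CC[C@@H](O[Si](C)(C)C(C)(C)C)[C@@]1(C)C=CC(O)(CCO)CC1 | intermediate
11 | (4R)-4-[(1R)-1-(TBSO)but-3-en-1-yl]-1-[2-(TBSO)ethyl]-4-methylcyclohex-2-en-1-ol (C1 epimers) | C=CC[C@@H](O[Si](C)(C)C(C)(C)C)[C@@]1(C)C=CC(O)(CCO[Si](C)(C)C(C)(C)C)CC1 | intermediate
12 | (6S)-6-[(1R)-1-(TBSO)but-3-en-1-yl]-3-[2-(TBSO)ethyl]-6-methylcyclohex-2-en-1-one | C=CC[C@@H](O[Si](C)(C)C(C)(C)C)[C@@]1(C)C(=O)C=C(CCO[Si](C)(C)C(C)(C)C)CC1 | intermediate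
13 | (2S,5S)-2-[(1R)-1-(TBSO)but-3-en-1-yl]-5-[2-(TBSO)ethyl]-2-methylcyclohexan-1-one | C=CC[C@@H](O[Si](C)(C)C(C)(C)C)[C@@]1(C)C(=O)C[C@H](CCO[Si](C)(C)C(C)(C)C)CC1 | intermediate
14 | (3R)-3-(TBSO)-3-{(1S,4S)-4-[2-(TBSO)ethyl]-1-methyl-2-oxocyclohexyl}propanal | O=CC[C@@H](O[Si](C)(C)C(C)(C)C)[C@@]1(C)C(=O)C[C@H](CCO[Si](C)(C)C(C)(C)C)CC1 | intermediate
15 | (2S,5S)-2-[(1R)-1-(TBSO)-3-hydroxypropyl]-5-[2-(TBSO)ethyl]-2-methylcyclohexan-1-one | OCC[C@@H](O[Si](C)(C)C(C)(C)C)[C@@]1(C)C(=O)C[C@H](CCO[Si](C)(C)C(C)(C)C)CC1 | intermediate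
16 | (2S,5S)-2-[(1R)-3-bromo-1-(TBSO)propyl]-5-[2-(TBSO)ethyl]-2-methylcyclohexan-1-one | BrCC[C@@H](O[Si](C)(C)C(C)(C)C)[C@@]1(C)C(=O)C[C@H](CCO[Si](C)(C)C(C)(C)C)CC1 | intermediate
17 | (4S,7S)-7-[(1R)-3-bromo-1-(TBSO)propyl]-4-[2-(TBSO)ethyl]-7-methyloxepan-2-one | BrCC[C@@H](O[Si](C)(C)C(C)(C)C)[C@@]1(C)OC(=O)C[C@H](CCO[Si](C)(C)C(C)(C)C)CC1 | intermediate
18 | but-2-yn-1-ol | CC#CCO | starting material
19 | sodium 2,2-bis(2-methoxyethoxy)-3-methyl-2,5-dihydro-1,2-oxaaluminol-2-uide (cyclic alkenylalanate) | CC1=CCO[Al-]1(OCCOC)OCCOC.[Na+] | intermediate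
20 | (Z)-3-iodobut-2-en-1-ol | OC/C=C(/C)I | intermediate
21 | (Z)-1-bromo-3-iodobut-2-ene | BrC/C=C(/C)I | intermediate
22 | prop-1-ynylmagnesium bromide | CC#C[Mg]Br | starting material
23 | (Z)-2-iodohept-2-en-5-yne | CC#CC/C=C(/C)I | intermediate
24 | alkylzinc bromide from 17 (zinc on C9) | Br[Zn]CC[C@@H](O[Si](C)(C)C(C)(C)C)[C@@]1(C)OC(=O)C[C@H](CCO[Si](C)(C)C(C)(C)C)CC1 | intermediate
25 | (4S,7S)-7-[(1R,4Z)-1-(TBSO)-4-methylnon-4-en-7-yn-1-yl]-4-[2-(TBSO)ethyl]-7-methyloxepan-2-one | CC#CC/C=C(/C)CC[C@@H](O[Si](C)(C)C(C)(C)C)[C@@]1(C)OC(=O)C[C@H](CCO[Si](C)(C)C(C)(C)C)CC1 | intermediate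
26 | alkenylzirconocene chloride from 25 (zirconium on C4, trans to C6; cyclopentadienyl rings drawn σ-bonded) | Cl[Zr](C1C=CC=C1)(C1C=CC=C1)/C(C)=C/C/C=C(/C)CC[C@@H](O[Si](C)(C)C(C)(C)C)[C@@]1(C)OC(=O)C[C@H](CCO[Si](C)(C)C(C)(C)C)CC1 | intermediate
27 | (4S,7S)-7-[(1R,4Z,7E)-1-(TBSO)-8-iodo-4-methylnona-4,7-dien-1-yl]-4-[2-(TBSO)ethyl]-7-methyloxepan-2-one | I/C(C)=C/C/C=C(/C)CC[C@@H](O[Si](C)(C)C(C)(C)C)[C@@]1(C)OC(=O)C[C@H](CCO[Si](C)(C)C(C)(C)C)CC1 | intermediate
28 | 3-(dimethylaminomethyl) derivative of 27 (Mannich base, C15 epimers) | I/C(C)=C/C/C=C(/C)CC[C@@H](O[Si](C)(C)C(C)(C)C)[C@@]1(C)OC(=O)C(CN(C)C)[C@H](CCO[Si](C)(C)C(C)(C)C)CC1 | intermediate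
29 | trimethylammonium iodide of 28 (C15 epimers) | I/C(C)=C/C/C=C(/C)CC[C@@H](O[Si](C)(C)C(C)(C)C)[C@@]1(C)OC(=O)C(C[N+](C)(C)C)[C@H](CCO[Si](C)(C)C(C)(C)C)CC1.[I-] | intermediate
30 | (4S,7S)-7-[(1R,4Z,7E)-1-(TBSO)-8-iodo-4-methylnona-4,7-dien-1-yl]-4-[2-(TBSO)ethyl]-7-methyl-3-methylideneoxepan-2-one | I/C(C)=C/C/C=C(/C)CC[C@@H](O[Si](C)(C)C(C)(C)C)[C@@]1(C)OC(=O)C(=C)[C@H](CCO[Si](C)(C)C(C)(C)C)CC1 | intermediate
31 | (4S,7S)-7-[(1R,4Z,7E)-1-(TBSO)-8-iodo-4-methylnona-4,7-dien-1-yl]-4-(2-hydroxyethyl)-7-methyl-3-methylideneoxepan-2-one | I/C(C)=C/C/C=C(/C)CC[C@@H](O[Si](C)(C)C(C)(C)C)[C@@]1(C)OC(=O)C(=C)[C@H](CCO)CC1 | intermediate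
32 | 2-{(4S,7S)-7-[(1R,4Z,7E)-1-(TBSO)-8-iodo-4-methylnona-4,7-dien-1-yl]-7-methyl-3-methylidene-2-oxooxepan-4-yl}acetaldehyde | I/C(C)=C/C/C=C(/C)CC[C@@H](O[Si](C)(C)C(C)(C)C)[C@@]1(C)OC(=O)C(=C)[C@H](CC=O)CC1 | intermediate
33 | 2-{(4S,7S)-7-[(1R,4Z,7E)-1-hydroxy-8-iodo-4-methylnona-4,7-dien-1-yl]-7-methyl-3-methylidene-2-oxooxepan-4-yl}acetaldehyde | I/C(C)=C/C/C=C(/C)CC[C@@H](O)[C@@]1(C)OC(=O)C(=C)[C@H](CC=O)CC1 | intermediate
34 | (1R,4Z,7E)-8-iodo-4-methyl-1-[(2S,5S)-2-methyl-6-methylidene-7-oxo-5-(2-oxoethyl)oxepan-2-yl]nona-4,7-dien-1-yl acetate | I/C(C)=C/C/C=C(/C)CC[C@@H](OC(C)=O)[C@@]1(C)OC(=O)C(=C)[C@H](CC=O)CC1 | intermediate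
35 | (1S,4E,7Z,11R,12S)-11-acetoxy-3-hydroxycembra-4,7,15(17)-trien-16,12-olide, C3 epimers | C=C1C(=O)O[C@@]2(C)CC[C@H]1CC(O)/C(C)=C/C/C=C(/C)CC[C@H]2OC(C)=O | intermediate
36 | (1S,4E,7Z,11R,12S)-11-acetoxy-3-oxocembra-4,7,15(17)-trien-16,12-olide | C=C1C(=O)O[C@@]2(C)CC[C@H]1CC(=O)/C(C)=C/C/C=C(/C)CC[C@H]2OC(C)=O | intermediate
37 | CNP0130972.9, (1S,3S,4E,7Z,11R,12S)-11-acetoxy-3-hydroxycembra-4,7,15(17)-trien-16,12-olide | C=C1C(=O)O[C@@]2(C)CC[C@H]1C[C@H](O)/C(C)=C/C/C=C(/C)CC[C@H]2OC(C)=O | target

## Step count and least certain steps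

Total: 24 steps. Longest linear sequence: 21 steps (steps 1–11 and 15–24); steps 12–14 make fragment 23.

**Step 1 (key step).** What may go wrong: insufficient enantioselectivity or conversion, because a hydrogen-bond catalyst activates weakly at −80 °C and an uncatalysed background reaction competes; some loss of the formyl enone during the acidic work-up is also possible. Fallback, from 2 back to 4, with auxiliary instead of catalyst control: trans-2,5-diphenylpyrrolidine (whichever antipode leads to (R)-4) is condensed with 4-methoxybut-3-en-2-one to the vinylogous amide F1, which is silylated (KN(SiMe3)2, TBSCl) to the chiral aminosiloxydiene F2. Thermal cycloaddition of F2 with 2 gives cycloadduct F3, and HF in MeCN releases the auxiliary and gives 4.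

**Step 8.** What may go wrong: poor facial selectivity if the chiral ligand and the existing C11/C12 centres are mismatched, and slow hydrocupration of the terminal alkene if the mixture warms. Fallback, from 12 to 13 without new compounds and under substrate instead of catalyst control: dissolving-metal reduction (Li, NH3, t-BuOH, −78 °C, then NH4Cl). Stereoelectronically controlled β-protonation should favour the isomer with the C2 chain and the C11 chain both equatorial, which is the trans isomer needed.

**Step 16.** What may go wrong: incomplete regiocontrol on the methyl alkyne and partial reduction of the lactone by the excess zirconium hydride. Fallback, from 17 and 23 back to 27, with the hydrometallation moved to the fragment: zirconium-catalysed hydroboration of 23 with pinacolborane gives the alkenylboronate F4, which can be purified at fragment level. The base-free Negishi coupling of 24 (from 17) with the C–I bond of F4 leaves the boronate untouched and gives F5. Iododeboronation with NaI and chloramine-T, with retention, gives 27.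

**Step 22.** What may go wrong: oligomerisation, slow addition of a hindered alkenylchromium species in a 14-membered closure, or interception by the enoate. Fallback, from 25 back to 35, with a ring closure that needs no alkenyl iodide: the operations of steps 17–21 applied to 25 give in turn Mannich base F6, its methiodide F7, methylene lactone F8, primary alcohol F9, ynal F10, hydroxy ynal F11 and acetoxy ynal F12. A nickel-catalysed reductive alkyne–aldehyde macrocyclisation of F12 (Ni(cod)2 as zerovalent nickel, PBu3, Et3B, high dilution) forms C3–C4 by syn addition across the alkyne and gives the 4E allylic alcohols 35.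

**Step 24.** What may go wrong: the facial preference of the macrocyclic enone may oppose the catalyst, giving the 3R epimer, and some conjugate reduction is possible. Fallback, from 34 to 37 without new compounds, setting C3 in the ring closure itself: the Nozaki–Hiyama–Kishi reaction of 34 is run with CrCl2 bound to a chiral oxazoline–sulfonamide ligand, so that the alkenylchromium species adds to one face of the aldehyde and the oxidation–reduction pair is not needed.

## Further compounds

F1 | step 1 | (E)-4-(trans-2,5-diphenylpyrrolidin-1-yl)but-3-en-2-one (hand of the auxiliary not drawn in F1–F3) | CC(=O)/C=C/N1C(c2ccccc2)CCC1c1ccccc1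
F2 | step 1 | (E)-1-(trans-2,5-diphenylpyrrolidin-1-yl)-3-(tert-butyldimethylsilyloxy)buta-1,3-diene | C=C(O[Si](C)(C)C(C)(C)C)/C=C/N1C(c2ccccc2)CCC1c1ccccc1
F3 | step 1 | (1R,2S)-2-(trans-2,5-diphenylpyrrolidin-1-yl)-1-methyl-4-(tert-butyldimethylsilyloxy)cyclohex-3-ene-1-carbaldehyde | O=C[C@]1(C)CCC(O[Si](C)(C)C(C)(C)C)=C[C@@H]1N1C(c2ccccc2)CCC1c1ccccc1
F0 | step 8 | none | none
F4 | step 16 | 2-[(2Z,5Z)-6-iodohepta-2,5-dien-2-yl]-4,4,5,5-tetramethyl-1,3,2-dioxaborolane (boron trans to C6) | CC1(C)OB(OC1(C)C)/C(C)=C/C/C=C(/C)I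
F5 | step 16 | boronate analogue of 27 (pinacolboryl in place of iodine on C4) | CC1(C)OB(OC1(C)C)/C(C)=C/C/C=C(/C)CC[C@@H](O[Si](C)(C)C(C)(C)C)[C@@]1(C)OC(=O)C[C@H](CCO[Si](C)(C)C(C)(C)C)CC1
F6 | step 22 | 3-(dimethylaminomethyl) derivative of 25 (C15 epimers) | CC#CC/C=C(/C)CC[C@@H](O[Si](C)(C)C(C)(C)C)[C@@]1(C)OC(=O)C(CN(C)C)[C@H](CCO[Si](C)(C)C(C)(C)C)CC1
F7 | step 22 | trimethylammonium iodide of F6 | CC#CC/C=C(/C)CC[C@@H](O[Si](C)(C)C(C)(C)C)[C@@]1(C)OC(=O)C(C[N+](C)(C)C)[C@H](CCO[Si](C)(C)C(C)(C)C)CC1.[I-]
F8 | step 22 | (4S,7S)-7-[(1R,4Z)-1-(TBSO)-4-methylnon-4-en-7-yn-1-yl]-4-[2-(TBSO)ethyl]-7-methyl-3-methylideneoxepan-2-one | CC#CC/C=C(/C)CC[C@@H](O[Si](C)(C)C(C)(C)C)[C@@]1(C)OC(=O)C(=C)[C@H](CCO[Si](C)(C)C(C)(C)C)CC1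
F9 | step 22 | (4S,7S)-7-[(1R,4Z)-1-(TBSO)-4-methylnon-4-en-7-yn-1-yl]-4-(2-hydroxyethyl)-7-methyl-3-methylideneoxepan-2-one | CC#CC/C=C(/C)CC[C@@H](O[Si](C)(C)C(C)(C)C)[C@@]1(C)OC(=O)C(=C)[C@H](CCO)CC1
F10 | step 22 | 2-{(4S,7S)-7-[(1R,4Z)-1-(TBSO)-4-methylnon-4-en-7-yn-1-yl]-7-methyl-3-methylidene-2-oxooxepan-4-yl}acetaldehyde | CC#CC/C=C(/C)CC[C@@H](O[Si](C)(C)C(C)(C)C)[C@@]1(C)OC(=O)C(=C)[C@H](CC=O)CC1
F11 | step 22 | 2-{(4S,7S)-7-[(1R,4Z)-1-hydroxy-4-methylnon-4-en-7-yn-1-yl]-7-methyl-3-methylidene-2-oxooxepan-4-yl}acetaldehyde | CC#CC/C=C(/C)CC[C@@H](O)[C@@]1(C)OC(=O)C(=C)[C@H](CC=O)CC1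
F12 | step 22 | (1R,4Z)-4-methyl-1-[(2S,5S)-2-methyl-6-methylidene-7-oxo-5-(2-oxoethyl)oxepan-2-yl]non-4-en-7-yn-1-yl acetate | CC#CC/C=C(/C)CC[C@@H](OC(C)=O)[C@@]1(C)OC(=O)C(=C)[C@H](CC=O)CC1
F0 | step 24 | none | none
A1 | alternative 1 | macrocyclic triene sulfone (either C9 epimer) | C=C(CO[Si](C)(C)C(C)(C)C)[C@@H]1C[C@H](O[Si](C)(C)C(C)(C)C)/C(C)=C/C/C=C(/C)C(S(=O)(=O)c2ccccc2)C/C=C(\C)CC1
A2 | alternative 1 | linear C10 allylic bromide with C9 phenylsulfonylmethylene (seco form of A1) | BrC/C=C(\C)CC[C@H](C(=C)CO[Si](C)(C)C(C)(C)C)C[C@H](O[Si](C)(C)C(C)(C)C)/C(C)=C/C/C=C(/C)CS(=O)(=O)c1ccccc1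
A3 | alternative 2 | C4–C11 (4E,7Z)-iodo diene silyl ether | I/C(C)=C/C/C=C(/C)CCCO[Si](C)(C)C(C)(C)C
A4 | alternative 2 | [3-(tert-butyldimethylsilyloxy)propyl]magnesium bromide | CC(C)(C)[Si](C)(C)OCCC[Mg]Br
A5 | alternative 2 | propyne | CC#C
A6 | alternative 2 | (E)-1-bromo-3-iodobut-2-ene | I/C(C)=C/CBr
A7 | alternative 3 | C3 tert-butyldimethylsilyl ether of the target | C=C1C(=O)O[C@@]2(C)CC[C@H]1C[C@H](O[Si](C)(C)C(C)(C)C)/C(C)=C/C/C=C(/C)CC[C@H]2OC(C)=O
A8 | alternative 3 | macrocyclic C15 enol triflate with free C12 hydroxyl, C11 acetate and C3 silyl ether | C=C(OS(=O)(=O)C(F)(F)F)[C@@H]1C[C@H](O[Si](C)(C)C(C)(C)C)/C(C)=C/C/C=C(/C)CC[C@@H](OC(C)=O)[C@@](C)(O)CC1
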